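**Retrosynthetic overview**

- Numbering (eremophilane): ring A = C1–C5 and C10, ring B = C5–C10; C3 carries the senecioate, C4 a methyl, C5 the angular methyl, C7 the isopropenyl group, C8 the ketone, C9 the tiglate. All ring substituents are equatorial on a trans-decalin, so C7 and C9 (both alpha to the ketone) are thermodynamically controlled.
- Enabling feature: in ring B the C8 carbonyl is para to the methyl-bearing quaternary C5 and next to the C9 oxygen, and C10 carries the C1 methylene. Ring B is therefore a dearomatized 2-alkoxy-3,4-dimethylphenol. In ring A, O3 and the C4 methyl are trans-diequatorial beside C5, which is a trans-2,3-epoxybutyl unit opened at C4.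
- Key disconnection (C1–C2 and C4–C5 in one operation): the O,C-dianion of 2-(methoxymethoxy)-3,4-dimethylphenol plus (2R,3R)-epoxybutyl triflate. Benzylic alkylation is followed by dearomatizing para-alkylation of the phenoxide by the epoxide; this closes ring A, turns the flat arene into ring B and sets C3, C4 and C5.
- Ring order: ring B comes from the arene (from 2,3-dimethylphenol). The epoxide comes from crotyl alcohol by Sharpless epoxidation and is the only source of absolute configuration. Ring A is closed in the key step.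
- After the key step: ring B is saturated in two stages (hydrogenation of C6=C7, dissolving-metal reduction of C9=C10 to the trans fusion), the C7 side chain is added by acetone aldol and dehydration, and the two esters are attached.

Key step: step 6

Remark: crotyl alcohol is used as the E isomer; the Z isomer would give the cis-epoxide and hence the C4 epimer.

**Step 1**
Reactants: 1 2,3-dimethylphenol
Product: 2 2-hydroxy-3,4-dimethylbenzaldehyde
Conditions: MgCl2, Et3N, paraformaldehyde, MeCN, reflux
Reagents that add atoms: paraformaldehyde (formaldehyde), C=O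
Why: Casnati–Skattebøl ortho-formylation of the magnesium phenoxide should be fully regioselective because only one ortho position is free; the formyl group marks the carbon that becomes C8.

**Step 2**
Reactants: 2 2-hydroxy-3,4-dimethylbenzaldehyde
Product: 3 2-(methoxymethoxy)-3,4-dimethylbenzaldehyde
Conditions: MOMCl, i-Pr2NEt, CH2Cl2, 0 °C to rt
Reagents that add atoms: chloromethyl methyl ether, COCCl
Why: Williamson-type O-alkylation of the phenol puts a base-stable MOM acetal on the oxygen that becomes O9.

**Step 3**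
Reactants: 3 2-(methoxymethoxy)-3,4-dimethylbenzaldehyde
Product: 5 2-(methoxymethoxy)-3,4-dimethylphenol, via aryl formate 4 (not isolated)
Conditions: mCPBA, CH2Cl2, 0 °C to rt; then K2CO3 (cat.), MeOH, rt
Reagents that add atoms: 3-chloroperoxybenzoic acid, OOC(=O)c1cccc(Cl)c1
Why: Baeyer–Villiger (Dakin-type) oxidation of the electron-rich benzaldehyde proceeds with aryl migration to formate 4, which is methanolysed in the same flask to the phenol whose oxygen becomes the C8 carbonyl.

**Step 4**
Reactants: 6 (E)-but-2-en-1-ol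
Product: 7 [(2R,3R)-3-methyloxiran-2-yl]methanol
Conditions: Ti(OiPr)4 (cat.), D-(−)-diisopropyl tartrate (cat.), t-BuOOH, 4 Å molecular sieves, CH2Cl2, −20 °C
Reagents that add atoms: tert-butyl hydroperoxide, CC(C)(C)OO
Why: Sharpless asymmetric epoxidation of the E-allylic alcohol with the D-tartrate ligand should give the (2R,3R)-trans-epoxide, which carries the C3 and C4 configuration of the target.

**Step 5**
Reactants: 7 [(2R,3R)-3-methyloxiran-2-yl]methanol
Product: 8 [(2R,3R)-3-methyloxiran-2-yl]methyl trifluoromethanesulfonate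
Conditions: Tf2O, 2,6-lutidine, CH2Cl2, −78 °C; used at once
Reagents that add atoms: trifluoromethanesulfonic anhydride, O=S(=O)(OS(=O)(=O)C(F)(F)F)C(F)(F)F
Why: O-sulfonylation of the primary alcohol leaves both epoxide stereocentres untouched and gives an electrophile whose CH2–OTf carbon reacts far faster than either epoxide carbon.

**Step 6**
Reactants: 5 2-(methoxymethoxy)-3,4-dimethylphenol; 8 [(2R,3R)-3-methyloxiran-2-yl]methyl trifluoromethanesulfonate
Product: 11 (4aR,5R,6R)-6-hydroxy-1-(methoxymethoxy)-4a,5-dimethyl-5,6,7,8-tetrahydronaphthalen-2(4aH)-one, via benzylic O,C-dianion 9 (not isolated), via epoxy phenoxide 10 (not isolated)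
Conditions: n-BuLi (2.1 equiv), KOt-Bu (2.1 equiv), THF, −78 to −50 °C; 8, −78 °C; then t-BuOH, dilute to 0.01 M, 65 °C; NH4Cl (aq)
Reagents that add atoms: none
Why: Proposed new method: the n-BuLi/KOt-Bu superbase removes the phenol proton and then a proton of the C10 methyl group (meta to O−, chelated by the neighbouring OMOM group, hence more acidic than the para C5 methyl); the benzylic carbanion of 9 displaces the primary triflate of 8 by SN2 at −78 °C to form C1–C2, and on warming in t-BuOH the potassium phenoxide 10 opens the epoxide with its para carbon C5 to form C4–C5, which dearomatizes ring B to the cross-conjugated dienone. The closest known reaction types are C-alkylation of cresol O,C-dianions, selective triflate displacement in epoxy triflates, intramolecular para-alkylation of phenoxides by tethered sulfonates or halides (Ar2-6 participation) and 6-endo epoxide–arene cyclialkylation; what is new is their union in one flask with an epoxide as the electrophile of the dearomatizing alkylation. Ring A is closed by a 6-endo-tet opening of the epoxide at C4 (Ar2-6 mode), which should beat 5-exo attack at C3 because the attacking orbital of C5 is perpendicular to the arene plane and cannot reach C3 through a fused five-membered transition state. C3 keeps the epoxide configuration, C4 is inverted (anti SN2 opening, so the trans-epoxide gives the trans O3/C4-methyl pair), and the quaternary C5 is set by the chair-like transition state with O3 and the C4 methyl equatorial and the angular methyl axial (the C5 epimer would need a boat). The step needs C- over O-alkylation, secured because the phenoxide oxygen is meta to the tether and cannot reach the epoxide while high dilution and the protic medium suppress the intermolecular reaction. It also needs para (C5) over ortho (C9) attack, secured by the OMOM group, since ipso attack at the alkoxy-bearing, more hindered C9 would give the less stable linearly conjugated dienone.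

**Step 7**
Reactants: 11 (4aR,5R,6R)-6-hydroxy-1-(methoxymethoxy)-4a,5-dimethyl-5,6,7,8-tetrahydronaphthalen-2(4aH)-one
Product: 12 (4aR,5R,6R)-6-hydroxy-1-(methoxymethoxy)-4a,5-dimethyl-4,4a,5,6,7,8-hexahydronaphthalen-2(3H)-one
Conditions: H2 (1 atm), RhCl(PPh3)3 (cat.), benzene–EtOH, rt
Reagents that add atoms: none
Why: Homogeneous hydrogenation with RhCl(PPh3)3 should reduce only the unhindered disubstituted C6=C7 bond of the cross-conjugated dienone, as known for steroidal 1,4-dien-3-ones, and leave the tetrasubstituted alkoxy-enone C9=C10 bond; no stereocentre is formed.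

**Step 8**
Reactants: 12 (4aR,5R,6R)-6-hydroxy-1-(methoxymethoxy)-4a,5-dimethyl-4,4a,5,6,7,8-hexahydronaphthalen-2(3H)-one
Product: 14 (1S,4aR,5R,6R,8aR)-6-hydroxy-1-(methoxymethoxy)-4a,5-dimethyloctahydronaphthalen-2(1H)-one, via C8 enolate 13 (not isolated)
Conditions: Li, NH3(l), THF, −78 °C; isoprene; MeOH, −78 °C to rt
Reagents that add atoms: none
Why: Birch-type dissolving-metal reduction of the enone protonates the beta carbon C10 axially (by the C3 hydroxyl) to give the trans ring fusion, as with 4-en-3-one steroids; the C8 enolate 13 resists over-reduction, and protonation by MeOH followed by LiOMe equilibration puts the C9 OMOM group equatorial, because the axial epimer would be syn-axial to the angular methyl group.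

**Step 9**
Reactants: 14 (1S,4aR,5R,6R,8aR)-6-hydroxy-1-(methoxymethoxy)-4a,5-dimethyloctahydronaphthalen-2(1H)-one
Product: 16 (1S,3S,4aR,5R,6R,8aR)-6-hydroxy-3-(2-hydroxypropan-2-yl)-1-(methoxymethoxy)-4a,5-dimethyloctahydronaphthalen-2(1H)-one, via C7 enolate 15 (not isolated)
Conditions: LiN(i-Pr)2 (2.2 equiv), THF, −78 °C; ZnCl2; acetone, −78 to −40 °C; NH4Cl (aq)
Reagents that add atoms: acetone, CC(C)=O
Why: Kinetic deprotonation should occur at the C7 methylene and not at the hindered, alkoxy-bearing C9, and the zinc-mediated aldol addition of enolate 15 to acetone should take place anti to the axial angular methyl group to give the equatorial C7 side chain.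

**Step 10**
Reactants: 16 (1S,3S,4aR,5R,6R,8aR)-6-hydroxy-3-(2-hydroxypropan-2-yl)-1-(methoxymethoxy)-4a,5-dimethyloctahydronaphthalen-2(1H)-one
Product: 17 (1S,3S,4aR,5R,6R,8aR)-3-(2-hydroxypropan-2-yl)-1-(methoxymethoxy)-4a,5-dimethyl-6-[(3-methylbut-2-enoyl)oxy]octahydronaphthalen-2(1H)-one
Conditions: 3-methylbut-2-enoic acid, DCC, DMAP (cat.), CH2Cl2, rt
Reagents that add atoms: 3-methylbut-2-enoic acid, CC(C)=CC(=O)O
Why: Steglich esterification should acylate only the secondary equatorial C3 hydroxyl and leave the tertiary hydroxyl, and the carbodiimide method avoids the ketene pathway that deconjugates the acid chloride.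

**Step 11**
Reactants: 17 (1S,3S,4aR,5R,6R,8aR)-3-(2-hydroxypropan-2-yl)-1-(methoxymethoxy)-4a,5-dimethyl-6-[(3-methylbut-2-enoyl)oxy]octahydronaphthalen-2(1H)-one
Product: 18 (1S,3S,4aR,5R,6R,8aR)-1-(methoxymethoxy)-4a,5-dimethyl-6-[(3-methylbut-2-enoyl)oxy]-3-(prop-1-en-2-yl)octahydronaphthalen-2(1H)-one
Conditions: SOCl2, pyridine, CH2Cl2, −20 to 0 °C
Reagents that add atoms: none
Why: Dehydration of the tertiary alcohol through its chlorosulfite with pyridine as a weak base (E2, no enolate formation) should remove one of the six methyl hydrogens and give the terminal isopropenyl alkene in preference to the conjugated isopropylidene ketone; C7 keeps its configuration.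

**Step 12**
Reactants: 18 (1S,3S,4aR,5R,6R,8aR)-1-(methoxymethoxy)-4a,5-dimethyl-6-[(3-methylbut-2-enoyl)oxy]-3-(prop-1-en-2-yl)octahydronaphthalen-2(1H)-one
Product: 19 (1S,3S,4aR,5R,6R,8aR)-1-hydroxy-4a,5-dimethyl-6-[(3-methylbut-2-enoyl)oxy]-3-(prop-1-en-2-yl)octahydronaphthalen-2(1H)-one
Conditions: ZnBr2, n-PrSH, CH2Cl2, 0 °C
Reagents that add atoms: none
Why: Lewis acid/thiol acetal exchange cleaves the MOM ether quickly under non-protic conditions that should spare the beta,gamma-unsaturated ketone, the enoate and the alpha-ketol that is formed.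

**Step 13**
Reactants: 19 (1S,3S,4aR,5R,6R,8aR)-1-hydroxy-4a,5-dimethyl-6-[(3-methylbut-2-enoyl)oxy]-3-(prop-1-en-2-yl)octahydronaphthalen-2(1H)-one
Product: 20 (1S,3S,4aR,5R,6R,8aR)-4a,5-dimethyl-6-[(3-methylbut-2-enoyl)oxy]-2-oxo-3-(prop-1-en-2-yl)decahydronaphthalen-1-yl (2E)-2-methylbut-2-enoate (CNP0164025.1)
Conditions: (E)-2-methylbut-2-enoyl chloride, pyridine, DMAP (cat.), CH2Cl2, 0 °C to rt
Reagents that add atoms: (E)-2-methylbut-2-enoyl chloride, O=C(Cl)/C(C)=C/C
Why: DMAP-catalysed acylation of the equatorial C9 hydroxyl with the E acid chloride should give the tiglate with the stable E geometry retained; C7 and C9 already hold their thermodynamically preferred equatorial configurations.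

**Compound list**

1 | 2,3-dimethylphenol | Cc1cccc(O)c1C | starting material
2 | 2-hydroxy-3,4-dimethylbenzaldehyde | Cc1ccc(C=O)c(O)c1C | intermediate
3 | 2-(methoxymethoxy)-3,4-dimethylbenzaldehyde | COCOc1c(C)c(C)ccc1C=O | intermediate
4 | 2-(methoxymethoxy)-3,4-dimethylphenyl formate | COCOc1c(C)c(C)ccc1OC=O | intermediate (not isolated)
5 | 2-(methoxymethoxy)-3,4-dimethylphenol | COCOc1c(C)c(C)ccc1O | intermediate
6 | (E)-but-2-en-1-ol (crotyl alcohol) | C/C=C/CO | starting material
7 | [(2R,3R)-3-methyloxiran-2-yl]methanol | C[C@H]1O[C@@H]1CO | intermediate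
8 | [(2R,3R)-3-methyloxiran-2-yl]methyl trifluoromethanesulfonate | C[C@H]1O[C@@H]1COS(=O)(=O)C(F)(F)F | intermediate
9 | O,C-dianion of 5, dipotassium salt [potassium 2-(methoxymethoxy)-4-methyl-3-(potassiomethyl)phenolate] | [K+].[K+].[CH2-]c1c(C)ccc([O-])c1OCOC | intermediate (not isolated)
10 | potassium 2-(methoxymethoxy)-4-methyl-3-{2-[(2R,3R)-3-methyloxiran-2-yl]ethyl}phenolate | [K+].C[C@H]1O[C@@H]1CCc1c(C)ccc([O-])c1OCOC | intermediate (not isolated)
11 | (4aR,5R,6R)-6-hydroxy-1-(methoxymethoxy)-4a,5-dimethyl-5,6,7,8-tetrahydronaphthalen-2(4aH)-one | C1=C[C@]2(C)[C@@H](C)[C@H](O)CCC2=C(OCOC)C1=O | intermediate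
12 | (4aR,5R,6R)-6-hydroxy-1-(methoxymethoxy)-4a,5-dimethyl-4,4a,5,6,7,8-hexahydronaphthalen-2(3H)-one | C1C[C@]2(C)[C@@H](C)[C@H](O)CCC2=C(OCOC)C1=O | intermediate
13 | dilithium (4aR,5R,6R,8aR)-1-(methoxymethoxy)-4a,5-dimethyl-3,4,4a,5,6,7,8,8a-octahydronaphthalene-2,6-bis(olate) (C8 enolate, C3 alkoxide) | [Li+].[Li+].C1C[C@]2(C)[C@@H](C)[C@H]([O-])CC[C@H]2C(OCOC)=C1[O-] | intermediate (not isolated)
14 | (1S,4aR,5R,6R,8aR)-6-hydroxy-1-(methoxymethoxy)-4a,5-dimethyloctahydronaphthalen-2(1H)-one | C1C[C@]2(C)[C@@H](C)[C@H](O)CC[C@H]2[C@H](OCOC)C1=O | intermediate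
15 | dilithium (1S,4aR,5R,6R,8aR)-1-(methoxymethoxy)-4a,5-dimethyl-1,4,4a,5,6,7,8,8a-octahydronaphthalene-2,6-bis(olate) (C7 enolate, C3 alkoxide) | [Li+].[Li+].[O-]C1=CC[C@]2(C)[C@@H](C)[C@H]([O-])CC[C@H]2[C@@H]1OCOC | intermediate (not isolated)
16 | (1S,3S,4aR,5R,6R,8aR)-6-hydroxy-3-(2-hydroxypropan-2-yl)-1-(methoxymethoxy)-4a,5-dimethyloctahydronaphthalen-2(1H)-one | CC(C)(O)[C@@H]1C[C@]2(C)[C@@H](C)[C@H](O)CC[C@H]2[C@H](OCOC)C1=O | intermediate
17 | (1S,3S,4aR,5R,6R,8aR)-3-(2-hydroxypropan-2-yl)-1-(methoxymethoxy)-4a,5-dimethyl-6-[(3-methylbut-2-enoyl)oxy]octahydronaphthalen-2(1H)-one | CC(C)(O)[C@@H]1C[C@]2(C)[C@@H](C)[C@H](OC(=O)C=C(C)C)CC[C@H]2[C@H](OCOC)C1=O | intermediate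
18 | (1S,3S,4aR,5R,6R,8aR)-1-(methoxymethoxy)-4a,5-dimethyl-6-[(3-methylbut-2-enoyl)oxy]-3-(prop-1-en-2-yl)octahydronaphthalen-2(1H)-one | C=C(C)[C@@H]1C[C@]2(C)[C@@H](C)[C@H](OC(=O)C=C(C)C)CC[C@H]2[C@H](OCOC)C1=O | intermediate
19 | (1S,3S,4aR,5R,6R,8aR)-1-hydroxy-4a,5-dimethyl-6-[(3-methylbut-2-enoyl)oxy]-3-(prop-1-en-2-yl)octahydronaphthalen-2(1H)-one | C=C(C)[C@@H]1C[C@]2(C)[C@@H](C)[C@H](OC(=O)C=C(C)C)CC[C@H]2[C@H](O)C1=O | intermediate
20 | (1S,3S,4aR,5R,6R,8aR)-4a,5-dimethyl-6-[(3-methylbut-2-enoyl)oxy]-2-oxo-3-(prop-1-en-2-yl)decahydronaphthalen-1-yl (2E)-2-methylbut-2-enoate (CNP0164025.1) | C=C(C)[C@@H]1C[C@]2(C)[C@@H](C)[C@H](OC(=O)C=C(C)C)CC[C@H]2[C@H](OC(=O)/C(C)=C/C)C1=O | target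

**Step count and risks**

Total step count: 13. Longest linear sequence: 11 steps (steps 1–3 and 6–13); the epoxy triflate branch is 2 steps.

The three steps most likely to fail:

The first is step 6, the proposed new method. Under basic conditions the phenoxide may fail to open the epoxide through carbon: intermolecular O-alkylation, closure at C9 instead of C5, or 5-exo opening at C3 could take over. The fallback uses known reaction types in two separate operations and sets out from 5 and 8. The dianion alkylation alone is run and quenched at −78 °C, which should give the neutral epoxy phenol 2-(methoxymethoxy)-4-methyl-3-{2-[(2R,3R)-3-methyloxiran-2-yl]ethyl}phenol F1. Ring A is then closed by an acid-promoted 6-endo epoxide–arene cyclialkylation (Friedel–Crafts type) of the free phenol in (CF3)2CHOH at rt instead of by a phenoxide. The hydrogen-bond-activated epoxide is opened at C4 by the para carbon, and loss of the phenolic proton gives the dienone. The fallback rejoins the route at 11.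

The second is step 11. Elimination may run toward the acidic C7 hydrogen, or the new double bond may later migrate into conjugation, giving the isopropylidene ketone. The fallback sets out from 14 and attaches the isopropenyl group directly as an sp2 carbon, by alpha-alkenylation of the ketone enolate with 2-bromopropene under zerovalent palladium catalysis (Pd2(dba)3, P(t-Bu)3, LiN(SiMe3)2, toluene, rt). This should give (1S,3S,4aR,5R,6R,8aR)-6-hydroxy-1-(methoxymethoxy)-4a,5-dimethyl-3-(prop-1-en-2-yl)octahydronaphthalen-2(1H)-one F2. Steglich esterification of F2 with 3-methylbut-2-enoic acid then rejoins the route at 18, so that the aldol and the dehydration are both bypassed.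

The third is step 13. During the slow acylation of the hindered C9 hydroxyl, base may move the isopropenyl double bond into conjugation or transpose or epimerize the alpha-ketol. The fallback changes the order of events and sets out from 17. The MOM group is removed first (ZnBr2, n-PrSH) to give (1S,3S,4aR,5R,6R,8aR)-1-hydroxy-3-(2-hydroxypropan-2-yl)-4a,5-dimethyl-6-[(3-methylbut-2-enoyl)oxy]octahydronaphthalen-2(1H)-one F3. The C9 hydroxyl is then acylated with (E)-2-methylbut-2-enoyl chloride, pyridine and DMAP while C7 still carries the inert tertiary alcohol, giving (1S,3S,4aR,5R,6R,8aR)-3-(2-hydroxypropan-2-yl)-4a,5-dimethyl-6-[(3-methylbut-2-enoyl)oxy]-2-oxodecahydronaphthalen-1-yl (2E)-2-methylbut-2-enoate F4. Dehydration with SOCl2 and pyridine becomes the last step and returns to the route at 20, so that the isopropenyl ketone never meets acylation conditions.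

**Further compounds**

F1 | step 6 | 2-(methoxymethoxy)-4-methyl-3-{2-[(2R,3R)-3-methyloxiran-2-yl]ethyl}phenol | C[C@H]1O[C@@H]1CCc1c(C)ccc(O)c1OCOC
F2 | step 11 | (1S,3S,4aR,5R,6R,8aR)-6-hydroxy-1-(methoxymethoxy)-4a,5-dimethyl-3-(prop-1-en-2-yl)octahydronaphthalen-2(1H)-one | C=C(C)[C@@H]1C[C@]2(C)[C@@H](C)[C@H](O)CC[C@H]2[C@H](OCOC)C1=O
F3 | step 13 | (1S,3S,4aR,5R,6R,8aR)-1-hydroxy-3-(2-hydroxypropan-2-yl)-4a,5-dimethyl-6-[(3-methylbut-2-enoyl)oxy]octahydronaphthalen-2(1H)-one | CC(C)(O)[C@@H]1C[C@]2(C)[C@@H](C)[C@H](OC(=O)C=C(C)C)CC[C@H]2[C@H](O)C1=O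
F4 | step 13 | (1S,3S,4aR,5R,6R,8aR)-3-(2-hydroxypropan-2-yl)-4a,5-dimethyl-6-[(3-methylbut-2-enoyl)oxy]-2-oxodecahydronaphthalen-1-yl (2E)-2-methylbut-2-enoate | CC(C)(O)[C@@H]1C[C@]2(C)[C@@H](C)[C@H](OC(=O)C=C(C)C)CC[C@H]2[C@H](OC(=O)/C(C)=C/C)C1=O
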